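The route rests on cutting C9–C11, the bond between ring B and the side chain. Ring B carries oxygen at C6 and C8; at the diketone level (a trans-fused decalin-6,8-dione) C9, the methylene between C8 and the quaternary C10, becomes the terminal carbon of a β-diketone dianion. The key step condenses this dianion with an aldehyde ester that holds C11–C15 and the C13 stereocentre, giving the C9=C11 alkylidene dione; hydrogenation from the face opposite the C10 methyl then fixes C9. Afterwards the C8 carbonyl becomes the methyl carbinol (enol triflate, methylation, hydration) and the C6 carbonyl the β-acetate.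

Key step: step 8

Remark: labdane numbering is used throughout (ring A = C1–C5 and C10, ring B = C5–C10, side chain C11–C16, ester carbon C15, C17 = methyl on C8); (R)-3-methylglutaric acid monomethyl ester is assumed to be a commercial chiral-pool compound.

**Step 1**
Reactants: 1 3-methylcyclohex-2-en-1-one; 2 5-bromo-2-methylpent-2-ene
Product: 4 (S)-3-methyl-3-(4-methylpent-3-en-1-yl)cyclohexan-1-one, via homoprenyl Grignard reagent 3 (not isolated)
Conditions: Mg, Et2O (2 → 3); then 1, Cu(OTf)2 (3 mol%), chiral C2-symmetric imidazolinium salt (NHC precursor, 4 mol%, enantiomer that gives the (S)-ketone), Et2O, 0 °C; aq NH4Cl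
Reagents that add atoms: none
Why: Copper-catalysed asymmetric conjugate addition of a Grignard reagent to a β-substituted cyclohexenone; the chiral carbene–copper complex selects the enone face and so sets the quaternary C10.

**Step 2**
Reactants: 4 (S)-3-methyl-3-(4-methylpent-3-en-1-yl)cyclohexan-1-one
Product: 5 (4aR,8aS)-4a,8,8-trimethyloctahydronaphthalen-1(2H)-one
Conditions: MeSO3H (3 equiv), CH2Cl2, 0 → 23 °C; aq NaHCO3
Reagents that add atoms: none
Why: Cation–olefin cyclisation ended by a ketone enol (intramolecular α-tert-alkylation): Markovnikov protonation of the alkene gives the tertiary C4 cation, only the C5 enol carbon can reach it through a six-membered chair (carbonyl–ene or Prins adducts should revert under the protic conditions), and C5–H, α to the C6 ketone, settles trans to the C10 methyl.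

**Step 3**
Reactants: 5 (4aR,8aS)-4a,8,8-trimethyloctahydronaphthalen-1(2H)-one
Product: 6 (4aR,8aS)-4a,8,8-trimethyl-4a,5,6,7,8,8a-hexahydronaphthalen-1(4H)-one
Conditions: IBX (2 equiv), DMSO/fluorobenzene, 70 °C
Reagents that add atoms: none
Why: IBX dehydrogenation of a ketone to the enone; only C7–C8 can be desaturated because both other neighbours of C5 (C4 and C10) are quaternary.

**Step 4**
Reactants: 6 (4aR,8aS)-4a,8,8-trimethyl-4a,5,6,7,8,8a-hexahydronaphthalen-1(4H)-one
Product: 7 (4aR,8aS)-2,3-epoxy-4a,8,8-trimethyloctahydronaphthalen-1(2H)-one with the oxirane on the α face (7α,8α)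
Conditions: 30% aq H2O2, NaOH (0.2 equiv), MeOH, 0 °C
Reagents that add atoms: hydrogen peroxide (OO)
Why: Weitz–Scheffer nucleophilic epoxidation of the enone; hydroperoxide should add to C8 on the α face, away from the C10 methyl, though the oxirane configuration is lost in step 5.

**Step 5**
Reactants: 7 the 7α,8α-epoxy ketone
Product: 8 (4aR,8aS)-4a,8,8-trimethylhexahydronaphthalene-1,3(2H,4H)-dione
Conditions: Pd(PPh3)4 (5 mol%), 1,2-bis(diphenylphosphino)ethane (5 mol%), toluene, 100 °C
Reagents that add atoms: none
Why: Isomerisation of an α,β-epoxy ketone to the β-diketone catalysed by zerovalent palladium (cleavage of the C7–O bond next to the carbonyl, hydride shift from C8); this places the second ring-B oxygen on C8 and leaves C5 and C10 untouched.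

**Step 6**
Reactants: 9 (R)-5-methoxy-3-methyl-5-oxopentanoic acid
Product: 11 (S)-4-methyltetrahydro-2H-pyran-2-one, via hydroxy acid 10 (not isolated)
Conditions: LiBH4 (2 equiv), THF, 0 → 23 °C; then 2 M HCl, 23 °C
Reagents that add atoms: none
Why: Chemoselective borohydride reduction of the ester while the acid is masked as its lithium carboxylate, then acid-promoted lactonisation; the stereocentre is not involved (the descriptor changes only through CIP priorities).

**Step 7**
Reactants: 11 (S)-4-methyltetrahydro-2H-pyran-2-one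
Product: 13 methyl (S)-3-methyl-5-oxopentanoate, via hydroxy ester 12 (not isolated)
Conditions: NaOMe (0.1 equiv), MeOH, 0 °C; AcOH, concentrate cold; then TEMPO (0.1 equiv), PhI(OAc)2 (1.1 equiv), CH2Cl2, 23 °C
Reagents that add atoms: methanol (CO)
Why: Base-catalysed methanolysis opens the lactone and TEMPO-catalysed oxidation converts the primary alcohol to the aldehyde before it can relactonise; the stereocentre is β to both carbonyls and cannot epimerise.

**Step 8**
Reactants: 8 (4aR,8aS)-4a,8,8-trimethylhexahydronaphthalene-1,3(2H,4H)-dione; 13 methyl (S)-3-methyl-5-oxopentanoate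
Product: 16 methyl (13S,9(11)Z)-6,8-dioxo-17-norlabd-9(11)-en-15-oate, via dione dianion 14 (not isolated), via aldol adduct 15 (not isolated)
Conditions: LDA (2.1 equiv), THF, −78 → 0 → −78 °C; 13, −78 °C; aq NH4Cl; crude adduct, TsOH·H2O (0.1 equiv), toluene, 60 °C
Reagents that add atoms: none
Why: Two equivalents of LDA turn the enolised β-diketone 8 into its dilithium dianion 14, whose terminal carbon C9 (the only accessible γ-position, since C5 is a ring-fusion methine between two quaternary carbons) adds to the aldehyde carbon C11 of 13; acid-catalysed loss of water from the β-hydroxy ketone 15 then gives the conjugated C9=C11 alkylidene dione. The closest known reaction type is the γ-aldol reaction of β-dicarbonyl dianions followed by dehydration (aldol condensation). No ring is closed. No stereocentre is kept from this step: C9 and C11 become sp2 in 16 (either alkene geometry converges in step 9), C9 is set in step 9, and C13 is carried in unchanged from 13. The step needs attack through the γ-carbon C9 instead of the central C7 or oxygen, which the dianion secures because its terminal carbanion is by far its most nucleophilic site, and it needs addition to the aldehyde in the presence of the methyl ester, which the much higher electrophilicity of the aldehyde at −78 °C secures.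

**Step 9**
Reactants: 16 methyl (13S,9(11)Z)-6,8-dioxo-17-norlabd-9(11)-en-15-oate
Product: 17 methyl (13S)-6,8-dioxo-17-norlabdan-15-oate
Conditions: H2 (1 atm), 10% Pd/C, EtOAc, 23 °C
Reagents that add atoms: none
Why: Catalytic hydrogenation of the enone C=C: hydrogen should be delivered to the α face of C9=C11, opposite the axial C10 methyl, which sets 9α-H with the side chain β (equatorial); direct alkylation at C9 from that same open face would have given the wrong epimer.

**Step 10**
Reactants: 17 methyl (13S)-6,8-dioxo-17-norlabdan-15-oate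
Product: 18 methyl (13S)-6-oxo-8-(trifluoromethylsulfonyloxy)-17-norlabd-7-en-15-oate
Conditions: Tf2O (1.1 equiv), 2,6-lutidine (1.5 equiv), CH2Cl2, −78 °C
Reagents that add atoms: trifluoromethanesulfonic anhydride (O=S(=O)(OS(=O)(=O)C(F)(F)F)C(F)(F)F)
Why: Enol triflate formation from a β-diketone under kinetic conditions: O8, next to the tertiary C9, should react in preference to O6, which lies peri to the C4 gem-dimethyl group, so the C6 carbonyl is kept.

**Step 11**
Reactants: 18 methyl (13S)-6-oxo-8-(trifluoromethylsulfonyloxy)-17-norlabd-7-en-15-oate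
Product: 19 methyl (13S)-6-oxolabd-7-en-15-oate
Conditions: MeZnCl (1.5 equiv), Pd(PPh3)4 (5 mol%), THF, 0 → 23 °C
Reagents that add atoms: methylzinc chloride (C[Zn]Cl)
Why: Negishi coupling of the β-triflyloxy enone installs the C17 methyl with the C7=C8 double bond in place; ester and ketone are inert to the organozinc and C9 is not touched.

**Step 12**
Reactants: 19 methyl (13S)-6-oxolabd-7-en-15-oate
Product: 20 methyl (13S)-6β-hydroxylabd-7-en-15-oate
Conditions: NaBH4, CeCl3·7H2O, MeOH, −40 °C
Reagents that add atoms: none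
Why: Luche reduction (1,2-selective): hydride should attack C6 from the α face because the β face is screened by the axial methyls on C4 and C10, giving the axial 6β-alcohol.

**Step 13**
Reactants: 20 methyl (13S)-6β-hydroxylabd-7-en-15-oate
Product: 21 methyl (13S)-6β-acetoxylabd-7-en-15-oate
Conditions: Ac2O, DMAP, pyridine, 40 °C
Reagents that add atoms: acetic anhydride (CC(=O)OC(C)=O)
Why: DMAP-catalysed acylation of the hindered axial secondary alcohol; no other hydroxyl is present.

**Step 14**
Reactants: 21 methyl (13S)-6β-acetoxylabd-7-en-15-oate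
Product: 22 methyl (13S)-6β-acetoxy-8α-hydroxylabdan-15-oate (target)
Conditions: Co(acac)2 (0.2 equiv), PhSiH3 (2 equiv), O2 (1 atm), THF/i-PrOH, 0 → 23 °C
Reagents that add atoms: dioxygen (O=O)
Why: Mukaiyama hydration (hydrogen-atom transfer from a cobalt hydride, then O2 capture): hydrogen goes to C7 and the tertiary C8 radical should be trapped on the α face, since the β face carries the syn-axial C10 methyl and 6β-acetoxy group, giving 8α-OH with the C17 methyl β.

**Compound list**
1 | 3-methylcyclohex-2-en-1-one | CC1=CC(=O)CCC1 | starting material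
2 | 5-bromo-2-methylpent-2-ene | CC(C)=CCCBr | starting material
3 | (4-methylpent-3-en-1-yl)magnesium bromide | CC(C)=CCC[Mg]Br | intermediate
4 | (S)-3-methyl-3-(4-methylpent-3-en-1-yl)cyclohexan-1-one | O=C1C[C@](C)(CCC=C(C)C)CCC1 | intermediate
5 | (4aR,8aS)-4a,8,8-trimethyloctahydronaphthalen-1(2H)-one (trans-fused, C6 ketone, 5α-H, 10β-CH3) | C1[C@@]2(C)CCCC(C)(C)[C@@H]2C(=O)CC1 | intermediate
6 | (4aR,8aS)-4a,8,8-trimethyl-4a,5,6,7,8,8a-hexahydronaphthalen-1(4H)-one (C7=C8 enone) | C1[C@@]2(C)CCCC(C)(C)[C@@H]2C(=O)C=C1 | intermediate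
7 | 7α,8α-epoxide of 6 | C1[C@@]2(C)CCCC(C)(C)[C@@H]2C(=O)[C@H]3O[C@H]31 | intermediate
8 | (4aR,8aS)-4a,8,8-trimethylhexahydronaphthalene-1,3(2H,4H)-dione (6,8-dione) | C1[C@@]2(C)CCCC(C)(C)[C@@H]2C(=O)CC1=O | intermediate
9 | (R)-5-methoxy-3-methyl-5-oxopentanoic acid | OC(=O)C[C@@H](C)CC(=O)OC | starting material
10 | (S)-5-hydroxy-3-methylpentanoic acid | OC(=O)C[C@@H](C)CCO | intermediate
11 | (S)-4-methyltetrahydro-2H-pyran-2-one | O=C1C[C@@H](C)CCO1 | intermediate
12 | methyl (S)-5-hydroxy-3-methylpentanoate | COC(=O)C[C@@H](C)CCO | intermediate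
13 | methyl (S)-3-methyl-5-oxopentanoate | COC(=O)C[C@@H](C)CC=O | intermediate
14 | dilithium dianion of 8 | [Li+].[Li+].[O-]C1=CC([O-])=C[C@@]2(C)CCCC(C)(C)[C@H]12 | intermediate
15 | methyl (13S)-11-hydroxy-6,8-dioxo-17-norlabdan-15-oate (aldol adduct, 9α-substituent expected, C11 epimers) | COC(=O)C[C@@H](C)CC(O)[C@H]1[C@@]2(C)CCCC(C)(C)[C@@H]2C(=O)CC1=O | intermediate
16 | methyl (13S,9(11)Z)-6,8-dioxo-17-norlabd-9(11)-en-15-oate | COC(=O)C[C@@H](C)C/C=C1/[C@@]2(C)CCCC(C)(C)[C@@H]2C(=O)CC1=O | intermediate
17 | methyl (13S)-6,8-dioxo-17-norlabdan-15-oate | COC(=O)C[C@@H](C)CC[C@@H]1[C@@]2(C)CCCC(C)(C)[C@@H]2C(=O)CC1=O | intermediate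
18 | methyl (13S)-6-oxo-8-(trifluoromethylsulfonyloxy)-17-norlabd-7-en-15-oate | COC(=O)C[C@@H](C)CC[C@@H]1[C@@]2(C)CCCC(C)(C)[C@@H]2C(=O)C=C1OS(=O)(=O)C(F)(F)F | intermediate
19 | methyl (13S)-6-oxolabd-7-en-15-oate | COC(=O)C[C@@H](C)CC[C@@H]1[C@@]2(C)CCCC(C)(C)[C@@H]2C(=O)C=C1C | intermediate
20 | methyl (13S)-6β-hydroxylabd-7-en-15-oate | COC(=O)C[C@@H](C)CC[C@@H]1[C@@]2(C)CCCC(C)(C)[C@@H]2[C@H](O)C=C1C | intermediate
21 | methyl (13S)-6β-acetoxylabd-7-en-15-oate | COC(=O)C[C@@H](C)CC[C@@H]1[C@@]2(C)CCCC(C)(C)[C@@H]2[C@H](OC(C)=O)C=C1C | intermediate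
22 | methyl (13S)-6β-acetoxy-8α-hydroxylabdan-15-oate | COC(=O)C[C@@H](C)CC[C@@H]1[C@@]2(C)CCCC(C)(C)[C@@H]2[C@H](OC(C)=O)C[C@@]1(C)O | target

**Step count**
Total: 14 steps. Longest linear sequence: 12 steps (steps 1–5, then 8–14); the aldehyde branch (steps 6–7) joins at step 8.

**Steps most likely to fail**

Step 2. The tertiary cation may be captured by the ketone carbonyl (Prins or ene closure to bridged carbinols) or lost through alkene migration before the enol carbon attacks. Fallback, setting out from 1 and returning at 5: ring A is built by carbonyl chemistry instead. The same copper-catalysed asymmetric conjugate addition is run with [3-(2-methyl-1,3-dioxolan-2-yl)propyl]magnesium chloride F1 (from commercial 2-(3-chloropropyl)-2-methyl-1,3-dioxolane and Mg) to give ketal ketone (S)-3-methyl-3-[3-(2-methyl-1,3-dioxolan-2-yl)propyl]cyclohexan-1-one F2. Aqueous HCl, then TsOH in hot toluene, should unmask diketone (R)-3-methyl-3-(4-oxopentyl)cyclohexan-1-one F3 and close it by intramolecular aldol condensation (the only six-membered mode not excluded by Bredt's rule) to enone (R)-4a,8-dimethyl-3,4,4a,5,6,7-hexahydronaphthalen-1(2H)-one F4. Conjugate addition of Me2CuLi in the presence of BF3·OEt2 adds the second C4 methyl, and equilibrating protonation of the enolate gives 5.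

Step 10. The O-sulfonylation may show poor site selectivity or prefer O6, which would put the methyl on the wrong carbon. Fallback, setting out from 17 and returning at 19: the methyl is brought in as a nucleophile instead. Acid-catalysed enol etherification of 17 (2-methylpropan-1-ol, TsOH, benzene, water removal) gives the separable enol ethers; the C6 enol ether, methyl (13S)-6-(2-methylpropoxy)-8-oxo-17-norlabd-6-en-15-oate F5, is treated with MeLi/CeCl3 at −78 °C to give the carbinol methyl (13S)-8-hydroxy-8-methyl-6-(2-methylpropoxy)-17-norlabd-6-en-15-oate F6. Dilute HCl then hydrolyses the enol ether with loss of water (Stork–Danheiser transposition) to enone 19.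

Step 14. Capture of the C8 radical by O2 may show poor facial selectivity, or simple reduction of the alkene may compete. Fallback, setting out from 19 and returning at 22: the C8 oxygen is delivered by an ionic sequence. Nucleophilic epoxidation (t-BuOOH, DBU, CH2Cl2) on the α face gives methyl (13S)-7α,8α-epoxy-6-oxolabdan-15-oate F7. SmI2 (THF/MeOH, −90 °C) cleaves the C7–O bond next to the carbonyl to give methyl (13S)-8α-hydroxy-6-oxolabdan-15-oate F8. NaBH4 (MeOH, 0 °C) reduces the ketone from the α face to methyl (13S)-6β,8α-dihydroxylabdan-15-oate F9, and Ac2O/DMAP/pyridine acetylates only the secondary hydroxyl to give 22.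

**Further compounds**
F1 | step 2 | [3-(2-methyl-1,3-dioxolan-2-yl)propyl]magnesium chloride | CC1(CCC[Mg]Cl)OCCO1
F2 | step 2 | (S)-3-methyl-3-[3-(2-methyl-1,3-dioxolan-2-yl)propyl]cyclohexan-1-one | O=C1C[C@](C)(CCCC2(C)OCCO2)CCC1
F3 | step 2 | (R)-3-methyl-3-(4-oxopentyl)cyclohexan-1-one | O=C1C[C@](C)(CCCC(C)=O)CCC1
F4 | step 2 | (R)-4a,8-dimethyl-3,4,4a,5,6,7-hexahydronaphthalen-1(2H)-one | C1[C@@]2(C)CCCC(C)=C2C(=O)CC1
F5 | step 10 | methyl (13S)-6-(2-methylpropoxy)-8-oxo-17-norlabd-6-en-15-oate | COC(=O)C[C@@H](C)CC[C@@H]1[C@@]2(C)CCCC(C)(C)[C@@H]2C(OCC(C)C)=CC1=O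
F6 | step 10 | methyl (13S)-8-hydroxy-8-methyl-6-(2-methylpropoxy)-17-norlabd-6-en-15-oate (8β-OH expected) | COC(=O)C[C@@H](C)CC[C@@H]1[C@@]2(C)CCCC(C)(C)[C@@H]2C(OCC(C)C)=C[C@]1(C)O
F7 | step 14 | methyl (13S)-7α,8α-epoxy-6-oxolabdan-15-oate | COC(=O)C[C@@H](C)CC[C@@H]1[C@@]2(C)CCCC(C)(C)[C@@H]2C(=O)[C@H]3O[C@]31C
F8 | step 14 | methyl (13S)-8α-hydroxy-6-oxolabdan-15-oate | COC(=O)C[C@@H](C)CC[C@@H]1[C@@]2(C)CCCC(C)(C)[C@@H]2C(=O)C[C@@]1(C)O
F9 | step 14 | methyl (13S)-6β,8α-dihydroxylabdan-15-oate | COC(=O)C[C@@H](C)CC[C@@H]1[C@@]2(C)CCCC(C)(C)[C@@H]2[C@H](O)C[C@@]1(C)O
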